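Clerodane numbering is used: ring A = C1–C5, C10; ring B = C5–C10; C17 on C8, C18 on C4, C19 on C5, C20 on C9; side chain C11–C16.
Cuts (retro): C12–C13 (Heck) and the two ester C–O bonds; ring B at C7–C8 (ketyl closure) and C5–C6 ([3,3] shift), both undone in one step; then C8–C17 (MeLi on a lactone) and C9–C10 ([3,3] shift).
Enabling feature: the exocyclic C4=C18 alkene beside quaternary C5 and the oxygen on C6 are the footprint of a C18–O–C7H=C6H(OSi) allyl enol ether lying across the ring-A C4=C5 bond. Its [3,3] shift makes C5–C6 and unmasks a C7 aldehyde 1,6 to the C8 methyl ketone, and the cis-7,8-diol of ring B is what their samarium-mediated coupling gives.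
Forward: Hagemann's ester provides ring A with C18 and C19; a Claisen rearrangement with a lactate-derived allylic alcohol adds C8, C9, C11, C12 and C20; lactonization, methyl addition and ether formation set up the key step, which closes ring B; acylation and Heck coupling finish the target.
Stereochemistry: C9 and C10 from (S)-lactate by chair chirality transfer; C1 by hydride attack anti to the C10 substituent followed by inversion in the lactonization; C5 anti to the C9 group and C6 from the (Z)-enol silane in the key [3,3] shift; C7 and C8 from the samarium chelate in the ring closure.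
Key step: step 16
Remark: ylide 3 is taken as a purchasable stabilized ylide; if it is not, it is one step from tert-butyl 2-bromopropanoate and PPh3.

Step 1
Reactants: 1 ethyl (S)-lactate
Product: 2 ethyl (S)-2-[(tert-butyldimethylsilyl)oxy]propanoate
Conditions: TBSCl, imidazole, DMF, rt
Reagents that add atoms: tert-butyldimethylsilyl chloride, CC(C)(C)[Si](C)(C)Cl
Why: Standard silylation of a secondary alcohol protects the carbinol that later steers the first sigmatropic step and leaves the lactate stereocenter untouched.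

Step 2
Reactants: 2 ethyl (S)-2-[(tert-butyldimethylsilyl)oxy]propanoate; 3 tert-butyl 2-(triphenyl-λ5-phosphanylidene)propanoate
Product: 5 tert-butyl (2E,4S)-4-[(tert-butyldimethylsilyl)oxy]-2-methylpent-2-enoate, via aldehyde 4 (not isolated)
Conditions: iBu2AlH (1.05 equiv), CH2Cl2, −78 °C; then 3, −78 °C → rt
Reagents that add atoms: none
Why: Partial reduction of the ester and Wittig olefination of the aldehyde with the stabilized ylide in the same flask avoids racemization of the α-silyloxy aldehyde and should give the (E)-trisubstituted enoate, as stabilized α-methyl ylides usually do.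

Step 3
Reactants: 5 tert-butyl (2E,4S)-4-[(tert-butyldimethylsilyl)oxy]-2-methylpent-2-enoate
Product: 6 tert-butyl (2E,4S)-4-hydroxy-2-methylpent-2-enoate
Conditions: HF·pyridine, THF, 0 °C → rt
Reagents that add atoms: none
Why: Fluoride-mediated desilylation frees the allylic carbinol without touching the tert-butyl ester, and the (E)-geometry rules out lactonization.

Step 4
Reactants: 7 ethyl 2-methyl-4-oxocyclohex-2-ene-1-carboxylate (Hagemann's ester, racemic)
Product: 8 ethyl 4-ethoxy-2-methylcyclohexa-1,3-diene-1-carboxylate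
Conditions: HC(OEt)3, EtOH, TsOH (cat.), rt
Reagents that add atoms: triethyl orthoformate, CCOC(OCC)OCC
Why: Acid-catalysed dienol ether formation from an enone should give the linear, ester-conjugated 1-alkoxy-1,3-diene under thermodynamic control and removes the only stereocenter of the racemic starting material.

Step 5
Reactants: 8 ethyl 4-ethoxy-2-methylcyclohexa-1,3-diene-1-carboxylate; 6 tert-butyl (2E,4S)-4-hydroxy-2-methylpent-2-enoate
Product: 10 ethyl (3S)-3-[(2R,3E)-1-tert-butoxy-2-methyl-1-oxopent-3-en-2-yl]-2-methyl-4-oxocyclohex-1-ene-1-carboxylate, via allyl dienol ether 9 (not isolated)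
Conditions: 2,4-dinitrophenol (cat.), xylenes, 130 °C, EtOH distilled off
Reagents that add atoms: none
Why: Acid-catalysed alkoxy exchange followed by Claisen rearrangement of the allyl dienol ether forms C9–C10 at the enol α-carbon, and the chair transition state with the carbinol methyl group equatorial should transfer the (S)-configuration of 6 to quaternary C9 and to C10 while giving the (E)-propenyl group.

Step 6
Reactants: 10 ethyl (3S)-3-[(2R,3E)-1-tert-butoxy-2-methyl-1-oxopent-3-en-2-yl]-2-methyl-4-oxocyclohex-1-ene-1-carboxylate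
Product: 11 ethyl (3S)-3-[(2R)-1-tert-butoxy-2-methyl-1-oxobut-3-en-2-yl]-2-methyl-4-oxocyclohex-1-ene-1-carboxylate
Conditions: second-generation Hoveyda–Grubbs catalyst (5 mol%), ethylene (5 bar), toluene, 60 °C
Reagents that add atoms: ethylene, C=C
Why: Ethenolysis (cross-metathesis with ethylene) trims the propenyl group, whose methyl only served the chirality transfer, to the vinyl group needed for the last coupling, while the tetrasubstituted enoate should be inert to the ruthenium carbene.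

Step 7
Reactants: 11 ethyl (3S)-3-[(2R)-1-tert-butoxy-2-methyl-1-oxobut-3-en-2-yl]-2-methyl-4-oxocyclohex-1-ene-1-carboxylate
Product: 12 ethyl (3S,4S)-3-[(2R)-1-tert-butoxy-2-methyl-1-oxobut-3-en-2-yl]-4-hydroxy-2-methylcyclohex-1-ene-1-carboxylate
Conditions: NaBH4, MeOH, −20 °C
Reagents that add atoms: none
Why: Hydride reduction of the ring ketone should occur on the face opposite the pseudoaxial quaternary substituent of the neighbouring carbon, giving the alcohol with C1–OH cis to C9, and the tert-butyl ester cannot lactonize onto it.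

Step 8
Reactants: 12 ethyl (3S,4S)-3-[(2R)-1-tert-butoxy-2-methyl-1-oxobut-3-en-2-yl]-4-hydroxy-2-methylcyclohex-1-ene-1-carboxylate
Product: 14 ethyl (3R,3aS,7aR)-3-ethenyl-3,4-dimethyl-2-oxo-2,3,3a,6,7,7a-hexahydro-1-benzofuran-5-carboxylate, via triflate 13 (not isolated)
Conditions: Tf2O, pyridine, CH2Cl2, −78 °C → rt
Reagents that add atoms: none
Why: Intramolecular displacement of the triflate by the carbonyl oxygen of the tert-butyl ester with loss of 2-methylpropene (anchimeric lactonization, as in the closure of tert-butyl carbamates and esters onto sulfonates) should invert C1 to the trans relationship between the C1 oxygen and C9 that the target has, and the electron-poor C4=C5 alkene cannot compete as a homoallylic participant.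

Step 9
Reactants: 14 ethyl (3R,3aS,7aR)-3-ethenyl-3,4-dimethyl-2-oxo-2,3,3a,6,7,7a-hexahydro-1-benzofuran-5-carboxylate
Product: 15 ethyl (3S,4R)-4-hydroxy-2-methyl-3-[(3R)-3-methyl-4-oxopent-1-en-3-yl]cyclohex-1-ene-1-carboxylate
Conditions: MeLi (1.05 equiv), THF, −78 °C; then H2O
Reagents that add atoms: methyllithium, [Li]C
Why: Addition of one equivalent of methyllithium to the strained γ-lactone should stop at the tetrahedral intermediate, which collapses on work-up to the C8 methyl ketone (C17 introduced) and the free C1 hydroxyl, the hindered conjugated ethyl ester reacting more slowly at −78 °C.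

Step 10
Reactants: 15 ethyl (3S,4R)-4-hydroxy-2-methyl-3-[(3R)-3-methyl-4-oxopent-1-en-3-yl]cyclohex-1-ene-1-carboxylate
Product: 16 ethyl (3S,4R)-4-[(tert-butyldimethylsilyl)oxy]-2-methyl-3-[(3R)-3-methyl-4-oxopent-1-en-3-yl]cyclohex-1-ene-1-carboxylate
Conditions: TBSOTf, 2,6-lutidine, CH2Cl2, −78 → 0 °C
Reagents that add atoms: tert-butyldimethylsilyl trifluoromethanesulfonate, CC(C)(C)[Si](C)(C)OS(=O)(=O)C(F)(F)F
Why: Silylation with the silyl triflate protects the hindered C1 hydroxyl as an ether that is kept until the last step.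

Step 11
Reactants: 16 ethyl (3S,4R)-4-[(tert-butyldimethylsilyl)oxy]-2-methyl-3-[(3R)-3-methyl-4-oxopent-1-en-3-yl]cyclohex-1-ene-1-carboxylate
Product: 17 (3R)-3-[(1S,6R)-6-[(tert-butyldimethylsilyl)oxy]-3-(hydroxymethyl)-2-methylcyclohex-2-en-1-yl]-3-methylpent-4-en-2-ol (C2 epimers)
Conditions: iBu2AlH (4 equiv), CH2Cl2, −78 → 0 °C
Reagents that add atoms: none
Why: Hydride reduction turns the conjugated ester into the primary allylic alcohol needed for the ether tether and unavoidably the ketone into a carbinol, whose configuration does not matter because step 13 reoxidizes it.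

Step 12
Reactants: 17 (3R)-3-[(1S,6R)-6-[(tert-butyldimethylsilyl)oxy]-3-(hydroxymethyl)-2-methylcyclohex-2-en-1-yl]-3-methylpent-4-en-2-ol (C2 epimers); 18 2-bromo-1,1-diethoxyethane
Product: 19 (3R)-3-[(1S,6R)-6-[(tert-butyldimethylsilyl)oxy]-3-[(2,2-diethoxyethoxy)methyl]-2-methylcyclohex-2-en-1-yl]-3-methylpent-4-en-2-ol (C2 epimers)
Conditions: NaH, Bu4NI (cat.), DMF, 0 → 60 °C
Reagents that add atoms: none
Why: Williamson etherification should take place at the primary allylic alkoxide because the secondary hydroxyl next to quaternary C9 is far more hindered, and it brings in the two carbons that become C6 and C7.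

Step 13
Reactants: 19 (3R)-3-[(1S,6R)-6-[(tert-butyldimethylsilyl)oxy]-3-[(2,2-diethoxyethoxy)methyl]-2-methylcyclohex-2-en-1-yl]-3-methylpent-4-en-2-ol (C2 epimers)
Product: 20 (3R)-3-[(1S,6R)-6-[(tert-butyldimethylsilyl)oxy]-3-[(2,2-diethoxyethoxy)methyl]-2-methylcyclohex-2-en-1-yl]-3-methylpent-4-en-2-one
Conditions: Dess–Martin periodinane, CH2Cl2, rt
Reagents that add atoms: none
Why: Dess–Martin oxidation restores the C8 methyl ketone under conditions that should leave the acetal, the silyl ether and the alkenes intact.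

Step 14
Reactants: 20 (3R)-3-[(1S,6R)-6-[(tert-butyldimethylsilyl)oxy]-3-[(2,2-diethoxyethoxy)methyl]-2-methylcyclohex-2-en-1-yl]-3-methylpent-4-en-2-one
Product: 21 {[(3S,4R)-4-[(tert-butyldimethylsilyl)oxy]-2-methyl-3-[(3R)-3-methyl-4-oxopent-1-en-3-yl]cyclohex-1-en-1-yl]methoxy}acetaldehyde
Conditions: TESOTf, 2,4,6-collidine, CH2Cl2, 0 °C; then H2O
Reagents that add atoms: water, O
Why: Silyl triflate and collidine convert the diethyl acetal into a pyridinium intermediate that water hydrolyses to the aldehyde under non-acidic conditions compatible with the silyl ether and the allylic ether (mild acetal cleavage).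

Step 15
Reactants: 21 {[(3S,4R)-4-[(tert-butyldimethylsilyl)oxy]-2-methyl-3-[(3R)-3-methyl-4-oxopent-1-en-3-yl]cyclohex-1-en-1-yl]methoxy}acetaldehyde
Product: 22 (3R)-3-[(1S,6R)-6-[(tert-butyldimethylsilyl)oxy]-2-methyl-3-({[(Z)-2-[(triethylsilyl)oxy]ethenyl]oxy}methyl)cyclohex-2-en-1-yl]-3-methylpent-4-en-2-one
Conditions: TESOTf (1.05 equiv), Et3N, CH2Cl2, −78 → −30 °C
Reagents that add atoms: triethylsilyl trifluoromethanesulfonate, CC[Si](CC)(CC)OS(=O)(=O)C(F)(F)F
Why: Soft enolization of the α-alkoxy aldehyde with silyl triflate and amine should give mainly the (Z)-enol silane with the two oxygens cis, while the hindered methyl ketone enolizes more slowly.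

Step 16
Reactants: 22 (3R)-3-[(1S,6R)-6-[(tert-butyldimethylsilyl)oxy]-2-methyl-3-({[(Z)-2-[(triethylsilyl)oxy]ethenyl]oxy}methyl)cyclohex-2-en-1-yl]-3-methylpent-4-en-2-one
Product: 24 (1R,5R,6R,7S,8R,9R,10S)-1-[(tert-butyldimethylsilyl)oxy]-6-[(triethylsilyl)oxy]-13,14,15,16-tetranorcleroda-4(18),11-diene-7,8-diol, via aldehyde 23 (not isolated)
Conditions: PhMe, Et3N (trace), 135 °C, sealed tube; then, without isolation, SmI2 (3 equiv), t-BuOH, THF, −78 → 0 °C
Reagents that add atoms: none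
Why: Heating triggers a concerted suprafacial [3,3] shift of the allyl (Z)-2-silyloxyvinyl ether (C6=C7–O–C18–C4=C5) through a chair, which makes C5–C6, turns C7 into an aldehyde and moves the ring-A alkene to the exocyclic C4=C18 position; the epimerizable α-silyloxy aldehyde 23 is then reduced in the same flask by SmI2 to a ketyl that adds to the samarium-bound C8 ketone and makes C7–C8. The closest known types are the aliphatic Claisen rearrangement of allyl enol ethers that builds quaternary carbon (as in the enolate Claisen of glycolates) and the SmI2 pinacol cyclization of 1,6-keto aldehydes to cis-cyclohexane-1,2-diols. Ring B closes by 6-exo-trig attack of the C7 ketyl on the C8 carbonyl through a chair, and its fusion to ring A is trans because the sigmatropic shift has placed the C5 and C10 arms trans to each other on ring A. C5 is set by bond formation on the ring-A face opposite the pseudoaxial C9 group at C10, and C6 by the (Z)-enol geometry, which places the silyloxy group axial in the chair; C7 and C8 follow from the chelate that holds both oxygens cis on the face away from the axial C19 and C20 methyl groups and anti to the C6 silyloxy group, with the C8 methyl group equatorial. The step needs facial selectivity in the sigmatropic event and ketyl formation at the aldehyde ahead of the hindered ketone; the first is secured by the C10 substituent and the second by the easier reduction of the aldehyde and the absence of HMPA, which also keeps the C11 vinyl group and the C4 methylidene from acting as radical acceptors.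

Step 17
Reactants: 24 (1R,5R,6R,7S,8R,9R,10S)-1-[(tert-butyldimethylsilyl)oxy]-6-[(triethylsilyl)oxy]-13,14,15,16-tetranorcleroda-4(18),11-diene-7,8-diol
Product: 25 (1R,5R,6R,7S,8R,9R,10S)-1-[(tert-butyldimethylsilyl)oxy]-8-hydroxy-6-[(triethylsilyl)oxy]-13,14,15,16-tetranorcleroda-4(18),11-dien-7-yl 2-methylpropanoate
Conditions: (i-PrCO)2O, DMAP (cat.), pyridine, CH2Cl2, 0 °C → rt
Reagents that add atoms: isobutyric anhydride, CC(C)C(=O)OC(=O)C(C)C
Why: Nucleophile-catalysed acylation should take place at the secondary C7 hydroxyl and leave the tertiary axial C8 hydroxyl free.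

Step 18
Reactants: 25 (1R,5R,6R,7S,8R,9R,10S)-1-[(tert-butyldimethylsilyl)oxy]-8-hydroxy-6-[(triethylsilyl)oxy]-13,14,15,16-tetranorcleroda-4(18),11-dien-7-yl 2-methylpropanoate
Product: 26 (1R,5R,6R,7S,8R,9R,10S)-1-[(tert-butyldimethylsilyl)oxy]-6,8-dihydroxy-13,14,15,16-tetranorcleroda-4(18),11-dien-7-yl 2-methylpropanoate
Conditions: HF·pyridine, pyridine, THF, 0 °C
Reagents that add atoms: none
Why: Buffered HF should cleave the triethylsilyl ether much faster than the tert-butyldimethylsilyl ether, and the weakly acidic medium disfavours acyl migration from O7 to O6.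

Step 19
Reactants: 26 (1R,5R,6R,7S,8R,9R,10S)-1-[(tert-butyldimethylsilyl)oxy]-6,8-dihydroxy-13,14,15,16-tetranorcleroda-4(18),11-dien-7-yl 2-methylpropanoate
Product: 27 (1R,5R,6R,7S,8R,9R,10S)-6-acetoxy-1-[(tert-butyldimethylsilyl)oxy]-8-hydroxy-13,14,15,16-tetranorcleroda-4(18),11-dien-7-yl 2-methylpropanoate
Conditions: Ac2O, DMAP (cat.), pyridine, rt
Reagents that add atoms: acetic anhydride, CC(=O)OC(C)=O
Why: Nucleophile-catalysed acetylation of the secondary C6 hydroxyl completes the diester pattern while the tertiary C8 hydroxyl should stay free.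

Step 20
Reactants: 27 (1R,5R,6R,7S,8R,9R,10S)-6-acetoxy-1-[(tert-butyldimethylsilyl)oxy]-8-hydroxy-13,14,15,16-tetranorcleroda-4(18),11-dien-7-yl 2-methylpropanoate; 28 4-bromofuran-2(5H)-one
Product: 29 (1R,5R,6R,7S,8R,9R,10S)-6-acetoxy-1-[(tert-butyldimethylsilyl)oxy]-8-hydroxy-7-(2-methylpropanoyloxy)cleroda-4(18),11E,13-trien-15,16-olide
Conditions: Pd(OAc)2 (10 mol%), Bu4NCl, KOAc, DMF, 70 °C
Reagents that add atoms: none
Why: A Heck reaction under ligand-free phase-transfer conditions should couple the bromobutenolide at the terminal carbon of the vinyl group, β-hydride elimination can only give the conjugated (E)-C11=C12 alkene because C9 is quaternary, and the 1,1-disubstituted C4=C18 alkene is the poorer insertion partner.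

Step 21
Reactants: 29 (1R,5R,6R,7S,8R,9R,10S)-6-acetoxy-1-[(tert-butyldimethylsilyl)oxy]-8-hydroxy-7-(2-methylpropanoyloxy)cleroda-4(18),11E,13-trien-15,16-olide
Product: 30 (1R,5R,6R,7S,8R,9R,10S)-6-acetoxy-1,8-dihydroxy-7-(2-methylpropanoyloxy)cleroda-4(18),11E,13-trien-15,16-olide (CNP0215764.1)
Conditions: HF·pyridine, THF, rt
Reagents that add atoms: none
Why: Fluoride-mediated desilylation should remove the last silyl ether without affecting the two esters, the tertiary alcohol or the butenolide, and gives the target.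

Compound list
1 | ethyl (S)-lactate | C[C@H](O)C(=O)OCC | starting material
2 | ethyl (S)-2-[(tert-butyldimethylsilyl)oxy]propanoate | C[C@H](O[Si](C)(C)C(C)(C)C)C(=O)OCC | intermediate
3 | tert-butyl 2-(triphenyl-λ5-phosphanylidene)propanoate | CC(=P(c1ccccc1)(c1ccccc1)c1ccccc1)C(=O)OC(C)(C)C | starting material
4 | (S)-2-[(tert-butyldimethylsilyl)oxy]propanal | C[C@H](O[Si](C)(C)C(C)(C)C)C=O | intermediate
5 | tert-butyl (2E,4S)-4-[(tert-butyldimethylsilyl)oxy]-2-methylpent-2-enoate | C[C@H](O[Si](C)(C)C(C)(C)C)/C=C(\C)C(=O)OC(C)(C)C | intermediate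
6 | tert-butyl (2E,4S)-4-hydroxy-2-methylpent-2-enoate | C[C@H](O)/C=C(\C)C(=O)OC(C)(C)C | intermediate
7 | ethyl 2-methyl-4-oxocyclohex-2-ene-1-carboxylate (Hagemann's ester, racemic) | CCOC(=O)C1CCC(=O)C=C1C | starting material
8 | ethyl 4-ethoxy-2-methylcyclohexa-1,3-diene-1-carboxylate | CCOC(=O)C1=C(C)C=C(OCC)CC1 | intermediate
9 | ethyl 4-{[(2S,3E)-5-tert-butoxy-4-methyl-5-oxopent-3-en-2-yl]oxy}-2-methylcyclohexa-1,3-diene-1-carboxylate | CCOC(=O)C1=C(C)C=C(O[C@@H](C)/C=C(\C)C(=O)OC(C)(C)C)CC1 | intermediate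
10 | ethyl (3S)-3-[(2R,3E)-1-tert-butoxy-2-methyl-1-oxopent-3-en-2-yl]-2-methyl-4-oxocyclohex-1-ene-1-carboxylate | CCOC(=O)C1=C(C)[C@@H]([C@](C)(C(=O)OC(C)(C)C)/C=C/C)C(=O)CC1 | intermediate
11 | ethyl (3S)-3-[(2R)-1-tert-butoxy-2-methyl-1-oxobut-3-en-2-yl]-2-methyl-4-oxocyclohex-1-ene-1-carboxylate | CCOC(=O)C1=C(C)[C@@H]([C@](C)(C(=O)OC(C)(C)C)C=C)C(=O)CC1 | intermediate
12 | ethyl (3S,4S)-3-[(2R)-1-tert-butoxy-2-methyl-1-oxobut-3-en-2-yl]-4-hydroxy-2-methylcyclohex-1-ene-1-carboxylate | CCOC(=O)C1=C(C)[C@@H]([C@](C)(C(=O)OC(C)(C)C)C=C)[C@@H](O)CC1 | intermediate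
13 | ethyl (3S,4S)-3-[(2R)-1-tert-butoxy-2-methyl-1-oxobut-3-en-2-yl]-2-methyl-4-[(trifluoromethanesulfonyl)oxy]cyclohex-1-ene-1-carboxylate | CCOC(=O)C1=C(C)[C@@H]([C@](C)(C(=O)OC(C)(C)C)C=C)[C@@H](OS(=O)(=O)C(F)(F)F)CC1 | intermediate
14 | ethyl (3R,3aS,7aR)-3-ethenyl-3,4-dimethyl-2-oxo-2,3,3a,6,7,7a-hexahydro-1-benzofuran-5-carboxylate (trans-fused lactone) | CCOC(=O)C1=C(C)[C@H]2[C@@](C)(C=C)C(=O)O[C@@H]2CC1 | intermediate
15 | ethyl (3S,4R)-4-hydroxy-2-methyl-3-[(3R)-3-methyl-4-oxopent-1-en-3-yl]cyclohex-1-ene-1-carboxylate | CCOC(=O)C1=C(C)[C@@H]([C@](C)(C(C)=O)C=C)[C@H](O)CC1 | intermediate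
16 | ethyl (3S,4R)-4-[(tert-butyldimethylsilyl)oxy]-2-methyl-3-[(3R)-3-methyl-4-oxopent-1-en-3-yl]cyclohex-1-ene-1-carboxylate | CCOC(=O)C1=C(C)[C@@H]([C@](C)(C(C)=O)C=C)[C@H](O[Si](C)(C)C(C)(C)C)CC1 | intermediate
17 | (3R)-3-[(1S,6R)-6-[(tert-butyldimethylsilyl)oxy]-3-(hydroxymethyl)-2-methylcyclohex-2-en-1-yl]-3-methylpent-4-en-2-ol (C2 epimers) | OCC1=C(C)[C@@H]([C@](C)(C(C)O)C=C)[C@H](O[Si](C)(C)C(C)(C)C)CC1 | intermediate
18 | 2-bromo-1,1-diethoxyethane | BrCC(OCC)OCC | starting material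
19 | (3R)-3-[(1S,6R)-6-[(tert-butyldimethylsilyl)oxy]-3-[(2,2-diethoxyethoxy)methyl]-2-methylcyclohex-2-en-1-yl]-3-methylpent-4-en-2-ol (C2 epimers) | CCOC(COCC1=C(C)[C@@H]([C@](C)(C(C)O)C=C)[C@H](O[Si](C)(C)C(C)(C)C)CC1)OCC | intermediate
20 | (3R)-3-[(1S,6R)-6-[(tert-butyldimethylsilyl)oxy]-3-[(2,2-diethoxyethoxy)methyl]-2-methylcyclohex-2-en-1-yl]-3-methylpent-4-en-2-one | CCOC(COCC1=C(C)[C@@H]([C@](C)(C(C)=O)C=C)[C@H](O[Si](C)(C)C(C)(C)C)CC1)OCC | intermediate
21 | {[(3S,4R)-4-[(tert-butyldimethylsilyl)oxy]-2-methyl-3-[(3R)-3-methyl-4-oxopent-1-en-3-yl]cyclohex-1-en-1-yl]methoxy}acetaldehyde | O=CCOCC1=C(C)[C@@H]([C@](C)(C(C)=O)C=C)[C@H](O[Si](C)(C)C(C)(C)C)CC1 | intermediate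
22 | (3R)-3-[(1S,6R)-6-[(tert-butyldimethylsilyl)oxy]-2-methyl-3-({[(Z)-2-[(triethylsilyl)oxy]ethenyl]oxy}methyl)cyclohex-2-en-1-yl]-3-methylpent-4-en-2-one | CC[Si](CC)(CC)O/C=C\OCC1=C(C)[C@@H]([C@](C)(C(C)=O)C=C)[C@H](O[Si](C)(C)C(C)(C)C)CC1 | intermediate
23 | (2R)-2-[(1R,2S,3R)-3-[(tert-butyldimethylsilyl)oxy]-1-methyl-2-[(3R)-3-methyl-4-oxopent-1-en-3-yl]-6-methylidenecyclohexyl]-2-[(triethylsilyl)oxy]acetaldehyde | C=C1CC[C@@H](O[Si](C)(C)C(C)(C)C)[C@H]([C@](C)(C(C)=O)C=C)[C@@]1(C)[C@@H](O[Si](CC)(CC)CC)C=O | intermediate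
24 | (1R,5R,6R,7S,8R,9R,10S)-1-[(tert-butyldimethylsilyl)oxy]-6-[(triethylsilyl)oxy]-13,14,15,16-tetranorcleroda-4(18),11-diene-7,8-diol | C=C1CC[C@@H](O[Si](C)(C)C(C)(C)C)[C@H]2[C@@]1(C)[C@@H](O[Si](CC)(CC)CC)[C@H](O)[C@](C)(O)[C@]2(C)C=C | intermediate
25 | (1R,5R,6R,7S,8R,9R,10S)-1-[(tert-butyldimethylsilyl)oxy]-8-hydroxy-6-[(triethylsilyl)oxy]-13,14,15,16-tetranorcleroda-4(18),11-dien-7-yl 2-methylpropanoate | C=C1CC[C@@H](O[Si](C)(C)C(C)(C)C)[C@H]2[C@@]1(C)[C@@H](O[Si](CC)(CC)CC)[C@H](OC(=O)C(C)C)[C@](C)(O)[C@]2(C)C=C | intermediate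
26 | (1R,5R,6R,7S,8R,9R,10S)-1-[(tert-butyldimethylsilyl)oxy]-6,8-dihydroxy-13,14,15,16-tetranorcleroda-4(18),11-dien-7-yl 2-methylpropanoate | C=C1CC[C@@H](O[Si](C)(C)C(C)(C)C)[C@H]2[C@@]1(C)[C@@H](O)[C@H](OC(=O)C(C)C)[C@](C)(O)[C@]2(C)C=C | intermediate
27 | (1R,5R,6R,7S,8R,9R,10S)-6-acetoxy-1-[(tert-butyldimethylsilyl)oxy]-8-hydroxy-13,14,15,16-tetranorcleroda-4(18),11-dien-7-yl 2-methylpropanoate | C=C1CC[C@@H](O[Si](C)(C)C(C)(C)C)[C@H]2[C@@]1(C)[C@@H](OC(C)=O)[C@H](OC(=O)C(C)C)[C@](C)(O)[C@]2(C)C=C | intermediate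
28 | 4-bromofuran-2(5H)-one | BrC1=CC(=O)OC1 | starting material
29 | (1R,5R,6R,7S,8R,9R,10S)-6-acetoxy-1-[(tert-butyldimethylsilyl)oxy]-8-hydroxy-7-(2-methylpropanoyloxy)cleroda-4(18),11E,13-trien-15,16-olide | C=C1CC[C@@H](O[Si](C)(C)C(C)(C)C)[C@H]2[C@@]1(C)[C@@H](OC(C)=O)[C@H](OC(=O)C(C)C)[C@](C)(O)[C@]2(C)/C=C/C1=CC(=O)OC1 | intermediate
30 | (1R,5R,6R,7S,8R,9R,10S)-6-acetoxy-1,8-dihydroxy-7-(2-methylpropanoyloxy)cleroda-4(18),11E,13-trien-15,16-olide (CNP0215764.1) | C=C1CC[C@@H](O)[C@H]2[C@@]1(C)[C@@H](OC(C)=O)[C@H](OC(=O)C(C)C)[C@](C)(O)[C@]2(C)/C=C/C1=CC(=O)OC1 | target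

Total steps: 21. Longest linear sequence: 20 (steps 1–3, then 5–21).

Steps most likely to fail

Step 16. The [3,3] shift may lose facial or chair control at the crowded C5 terminus, the enol silane may decompose before it rearranges, or the ketyl may be reduced further instead of closing the ring. Fallback, from 17 back to 24: the primary allylic hydroxyl of 17 is acetylated selectively (Ac2O, pyridine, 0 °C) to give the allylic acetate F1, and Dess–Martin oxidation gives the methyl ketone F2. Palladium-catalysed borylation (B2pin2, Pd(dba)2, DMSO) then gives the allyl pinacol boronate F3. Allylboration of 2,2-dimethoxyacetaldehyde through the closed chair (attack at C5 anti to the C9 group, aldehyde substituent equatorial) should give the homoallylic alcohol F4 with the C5 and C6 configurations of the route. Silylation (TESOTf, 2,6-lutidine) gives the silyl ether F5, cleavage of the dimethyl acetal (TESOTf, 2,4,6-collidine; H2O) gives aldehyde 23, and the SmI2 cyclization, run as a separate step, gives 24.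

Step 8. Elimination of the triflate toward the ring diene, or capture by pyridine, may outrun participation of the ester. Fallback, from 12 back to 14: Mitsunobu inversion with 4-nitrobenzoic acid (PPh3, DIAD) gives the trans 4-nitrobenzoate F6, ethanolysis (K2CO3, EtOH) gives the trans hydroxy ester F7, and CF3CO2H in CH2Cl2 closes F7 to lactone 14 with loss of 2-methylpropene.

Step 20. Insertion into the vinyl group on quaternary C9 may be slow, and the bromobutenolide or the product diene may degrade or isomerize under the basic conditions. Fallback, from 27 back to 29: cross-metathesis of 27 with vinylboronic acid pinacol ester (second-generation Hoveyda–Grubbs catalyst, CH2Cl2, 40 °C) gives the (E)-alkenyl boronate F8, and Suzuki–Miyaura coupling of F8 with 28 (Pd(PPh3)4, K3PO4, THF/H2O) gives 29.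

Further compounds
F1 | step 16 | [(3S,4R)-4-[(tert-butyldimethylsilyl)oxy]-3-[(3R)-4-hydroxy-3-methylpent-1-en-3-yl]-2-methylcyclohex-1-en-1-yl]methyl acetate (carbinol epimers) | CC(=O)OCC1=C(C)[C@@H]([C@](C)(C(C)O)C=C)[C@H](O[Si](C)(C)C(C)(C)C)CC1
F2 | step 16 | [(3S,4R)-4-[(tert-butyldimethylsilyl)oxy]-2-methyl-3-[(3R)-3-methyl-4-oxopent-1-en-3-yl]cyclohex-1-en-1-yl]methyl acetate | CC(=O)OCC1=C(C)[C@@H]([C@](C)(C(C)=O)C=C)[C@H](O[Si](C)(C)C(C)(C)C)CC1
F3 | step 16 | (3R)-3-[(1S,6R)-6-[(tert-butyldimethylsilyl)oxy]-2-methyl-3-[(4,4,5,5-tetramethyl-1,3,2-dioxaborolan-2-yl)methyl]cyclohex-2-en-1-yl]-3-methylpent-4-en-2-one | CC1(C)OB(CC2=C(C)[C@@H]([C@](C)(C(C)=O)C=C)[C@H](O[Si](C)(C)C(C)(C)C)CC2)OC1(C)C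
F4 | step 16 | (3R)-3-[(1S,2R,6R)-6-[(tert-butyldimethylsilyl)oxy]-2-[(1R)-1-hydroxy-2,2-dimethoxyethyl]-2-methyl-3-methylidenecyclohexyl]-3-methylpent-4-en-2-one | C=C1CC[C@@H](O[Si](C)(C)C(C)(C)C)[C@H]([C@](C)(C(C)=O)C=C)[C@@]1(C)[C@@H](O)C(OC)OC
F5 | step 16 | (3R)-3-[(1S,2R,6R)-6-[(tert-butyldimethylsilyl)oxy]-2-[(1R)-2,2-dimethoxy-1-[(triethylsilyl)oxy]ethyl]-2-methyl-3-methylidenecyclohexyl]-3-methylpent-4-en-2-one | C=C1CC[C@@H](O[Si](C)(C)C(C)(C)C)[C@H]([C@](C)(C(C)=O)C=C)[C@@]1(C)[C@@H](O[Si](CC)(CC)CC)C(OC)OC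
F6 | step 8 | ethyl (3S,4R)-3-[(2R)-1-tert-butoxy-2-methyl-1-oxobut-3-en-2-yl]-2-methyl-4-[(4-nitrobenzoyl)oxy]cyclohex-1-ene-1-carboxylate | CCOC(=O)C1=C(C)[C@@H]([C@](C)(C(=O)OC(C)(C)C)C=C)[C@H](OC(=O)c2ccc(cc2)[N+](=O)[O-])CC1
F7 | step 8 | ethyl (3S,4R)-3-[(2R)-1-tert-butoxy-2-methyl-1-oxobut-3-en-2-yl]-4-hydroxy-2-methylcyclohex-1-ene-1-carboxylate | CCOC(=O)C1=C(C)[C@@H]([C@](C)(C(=O)OC(C)(C)C)C=C)[C@H](O)CC1
F8 | step 20 | (1R,5R,6R,7S,8R,9R,10S)-6-acetoxy-1-[(tert-butyldimethylsilyl)oxy]-8-hydroxy-12-(4,4,5,5-tetramethyl-1,3,2-dioxaborolan-2-yl)-13,14,15,16-tetranorcleroda-4(18),11E-dien-7-yl 2-methylpropanoate | C=C1CC[C@@H](O[Si](C)(C)C(C)(C)C)[C@H]2[C@@]1(C)[C@@H](OC(C)=O)[C@H](OC(=O)C(C)C)[C@](C)(O)[C@]2(C)/C=C/B1OC(C)(C)C(C)(C)O1
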